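**Plan**

1. Cuts, in retrosynthetic order: one C11–CH3 bond of the carbinol (MeMgBr on a C7 acetyl group, an oxidation-level helper); then the C5–C10 bond together with the C4–O(aryl) bond; then C6–C7 of a ten-membered ring (sulfonyl carbanion on an epoxide).
2. Enabling feature: C5–C10 is the bond shared by rings A and B, and C5 sits between C10 (quaternary, methyl) and C4 (tertiary, oxygen). Without that bond the carbocycle is a cyclodeca-1,5-diene (C1=C10, C4=C5), so protonation at C1 lets C5 bond to C10 across the ring and leaves C4 to a phenol oxygen of magnolol.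
3. Forward order: farnesyl chain (sulfone, terminal epoxy alcohol), then the ten-membered ring, then acetyl ketone 9, then rings A and B plus the aryl ether in one step, then C7 epimerization, then methyl addition.
4. Stereochemistry: C7 comes from the Sharpless epoxide (SN2 inversion on ring closure) and is made 7S on purpose. In the key step the 1(10)E/4Z geometry, a chair-like ring A array and anti C–C/C–O addition give the cis fusion and 4R,5S,10R, with the face chosen by the equatorial C7 acetyl group.
5. C7 is then turned to 7R by thermodynamic epimerization and fixed by the Grignard step. This equilibrium is the least certain stereochemical element of the route.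

Key step: step 8

Remark: geometrically pure (2Z,6E)-farnesol and magnolol are taken as purchasable; locants C1–C15 follow eudesmane/germacrane numbering (C4 ether carbon, C5 and C10 ring-fusion carbons, C7 side-chain carbon, C11 carbinol carbon).

**Step 1**
Reactants: 1 (2Z,6E)-farnesol
Product: 2 (2Z,6E)-farnesyl chloride
Conditions: NCS, Me2S, CH2Cl2, −30 to 0 °C
Reagents that add atoms: N-chlorosuccinimide, ClN1C(=O)CCC1=O
Why: Corey–Kim chlorination, in which the alkoxysulfonium salt of 1 is displaced by chloride at the primary allylic carbon in an SN2 sense, so the position and Z geometry of the 2,3-olefin should be kept.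

**Step 2**
Reactants: 2 (2Z,6E)-farnesyl chloride
Product: 3 (2Z,6E)-farnesyl phenyl sulfone
Conditions: PhSO2Na, DMF, rt
Reagents that add atoms: sodium benzenesulfinate, [Na+].[O-]S(=O)c1ccccc1
Why: SN2 S-alkylation of the sulfinate by the primary allylic chloride (sulfone formation) in a dipolar aprotic solvent, without allylic transposition.

**Step 3**
Reactants: 3 (2Z,6E)-farnesyl phenyl sulfone
Product: 4 (2E,6E,10Z)-12-(benzenesulfonyl)-2,6,10-trimethyldodeca-2,6,10-trien-1-ol
Conditions: SeO2 (10 mol %), t-BuOOH, salicylic acid (cat.), CH2Cl2, 0 °C to rt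
Reagents that add atoms: tert-butyl hydroperoxide, CC(C)(C)OO
Why: Riley-type SeO2 allylic oxidation (ene reaction then [2,3]-sigmatropic shift) should pick the terminal, most electron-rich trisubstituted olefin and there the methyl group trans to the chain, giving the E allylic alcohol, while the olefin next to the sulfone is deactivated.

**Step 4**
Reactants: 4 (2E,6E,10Z)-12-(benzenesulfonyl)-2,6,10-trimethyldodeca-2,6,10-trien-1-ol
Product: 5 [(2S,3S)-3-[(3E,7Z)-9-(benzenesulfonyl)-3,7-dimethylnona-3,7-dien-1-yl]-2-methyloxiran-2-yl]methanol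
Conditions: Ti(OiPr)4 (10 mol %), L-(+)-DET (12 mol %), t-BuOOH, 4 Å MS, CH2Cl2, −20 °C
Reagents that add atoms: tert-butyl hydroperoxide, CC(C)(C)OO
Why: Sharpless asymmetric epoxidation of the E-2-methyl allylic alcohol, where the L-(+)-tartrate catalyst should deliver oxygen to the face that gives the (2S,3S)-epoxy alcohol and the hydroxyl-directed reagent leaves the two other olefins alone.

**Step 5**
Reactants: 5 [(2S,3S)-3-[(3E,7Z)-9-(benzenesulfonyl)-3,7-dimethylnona-3,7-dien-1-yl]-2-methyloxiran-2-yl]methanol
Product: 7 (2R)-2-[(1R,3Z,7E)-2-(benzenesulfonyl)-4,8-dimethylcyclodeca-3,7-dien-1-yl]propane-1,2-diol (both epimers at ring C2), via dilithiated epoxy sulfone 6 (not isolated)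
Conditions: n-BuLi (2.2 equiv), DABCO, THF (0.005 M), −78 to −20 °C; then H2O
Reagents that add atoms: none
Why: double deprotonation gives the lithium alkoxide and the sulfonyl-stabilized allyl anion, whose alpha carbon should open the epoxide at its less substituted carbon in an intramolecular SN2 reaction under high dilution (the carbanion–epoxide closure used for ten-membered germacrane rings), so that inversion at that carbon sets the future C7 while the sulfonyl-bearing carbon forms as an inconsequential epimer mixture.

**Step 6**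
Reactants: 7 (2R)-2-[(1R,3Z,7E)-2-(benzenesulfonyl)-4,8-dimethylcyclodeca-3,7-dien-1-yl]propane-1,2-diol
Product: 8 (2R)-2-[(1S,3Z,7E)-4,8-dimethylcyclodeca-3,7-dien-1-yl]propane-1,2-diol
Conditions: PdCl2(dppp) (5 mol %), LiBHEt3 (excess), THF, 0 °C
Reagents that add atoms: none
Why: palladium-catalysed reductive desulfonylation of an allylic sulfone, in which the π-allylpalladium intermediate should take hydride at its less substituted terminus (the former sulfonyl carbon), so the trisubstituted 3Z olefin stays in place with its geometry held by the ring.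

**Step 7**
Reactants: 8 (2R)-2-[(1S,3Z,7E)-4,8-dimethylcyclodeca-3,7-dien-1-yl]propane-1,2-diol
Product: 9 1-[(1S,3Z,7E)-4,8-dimethylcyclodeca-3,7-dien-1-yl]ethan-1-one
Conditions: NaIO4, THF–H2O, 0 °C
Reagents that add atoms: none
Why: periodate glycol cleavage of the 1,2-diol under neutral conditions should unmask the methyl ketone without touching the olefins or the alpha stereocenter.

**Step 8**
Reactants: 9 1-[(1S,3Z,7E)-4,8-dimethylcyclodeca-3,7-dien-1-yl]ethan-1-one; 10 magnolol
Product: 11 1-[(2S,4aR,8R,8aS)-8-{[2'-hydroxy-5,5'-di(prop-2-en-1-yl)[1,1'-biphenyl]-2-yl]oxy}-4a,8-dimethyldecahydronaphthalen-2-yl]ethan-1-one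
Conditions: 10 (5 equiv), Tf2NH (5 mol %), 4 Å MS, CH2Cl2, −78 to −40 °C
Reagents that add atoms: none
Why: Tf2NH should protonate C1 of the 1(10)E olefin while C5 of the 4Z olefin bonds to C10 across the ring and a phenol oxygen of 10 adds to C4 antiperiplanar to the new C5–C10 bond; this is the proton-initiated transannular cation–olefin cyclization by which germacra-1(10),4-dienes close to eudesmanes with capture by water or alcohols. The single new C–C bond closes both six-membered rings at once, ring A (C10, C1–C5) in 6-endo and ring B (C5–C10) in 6-exo fashion with respect to C4=C5, through a chair-like array C10–C1–C2–C3–C4–C5. C10 and C5 are fixed by the E and Z geometries held in that chair (C9 equatorial and C6 axial on ring A, hence the cis fusion with the C10 methyl and H5 syn), and C4 by the anti addition across the Z olefin (C4 methyl syn to H5, oxygen anti). The face of the ten-membered ring is chosen by the C7 acetyl group lying equatorial on the chair-like developing ring B, which places it trans to the C10 methyl (4R,5S,7S,10R). O-capture over C-alkylation and over proton loss is a kinetic preference, helped by excess 10, low temperature and a catalytic non-nucleophilic acid; the two hydroxyls of 10 are equivalent and the excess keeps the etherification single.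

**Step 9**
Reactants: 11 1-[(2S,4aR,8R,8aS)-8-{[2'-hydroxy-5,5'-di(prop-2-en-1-yl)[1,1'-biphenyl]-2-yl]oxy}-4a,8-dimethyldecahydronaphthalen-2-yl]ethan-1-one
Product: 12 1-[(2R,4aR,8R,8aS)-8-{[2'-hydroxy-5,5'-di(prop-2-en-1-yl)[1,1'-biphenyl]-2-yl]oxy}-4a,8-dimethyldecahydronaphthalen-2-yl]ethan-1-one
Conditions: NaOMe, MeOH–THF, 40 °C; recovered 11 resubmitted
Reagents that add atoms: none
Why: base-mediated epimerization alpha to the ketone through the enolate (thermodynamic control), where the acetyl group is equatorial in both epimers but only the 7R epimer reaches it in the ring-flipped chair–chair form that has the C4 methyl equatorial and no longer 1,3-diaxial to the C10 methyl (at the price of an axial aryloxy group), so 12 should be modestly favoured.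

**Step 10**
Reactants: 12 1-[(2R,4aR,8R,8aS)-8-{[2'-hydroxy-5,5'-di(prop-2-en-1-yl)[1,1'-biphenyl]-2-yl]oxy}-4a,8-dimethyldecahydronaphthalen-2-yl]ethan-1-one
Product: 13 2-[(2R,4aR,8R,8aS)-8-{[2'-hydroxy-5,5'-di(prop-2-en-1-yl)[1,1'-biphenyl]-2-yl]oxy}-4a,8-dimethyldecahydronaphthalen-2-yl]propan-2-ol
Conditions: MeMgBr (4 equiv), LaCl3·2LiCl, THF, −20 to 0 °C; then H2O
Reagents that add atoms: methylmagnesium bromide, C[Mg]Br
Why: Grignard addition to the methyl ketone (the first equivalent is spent on the phenol), with LaCl3·2LiCl to suppress enolization so that the C7 configuration from step 9 is carried into the tertiary carbinol.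

**Compound list**

1 | (2Z,6E)-farnesol | OC/C=C(/C)CC/C=C(\C)CCC=C(C)C | starting material
2 | (2Z,6E)-farnesyl chloride | ClC/C=C(/C)CC/C=C(\C)CCC=C(C)C | intermediate
3 | (2Z,6E)-farnesyl phenyl sulfone | O=S(=O)(c1ccccc1)C/C=C(/C)CC/C=C(\C)CCC=C(C)C | intermediate
4 | (2E,6E,10Z)-12-(benzenesulfonyl)-2,6,10-trimethyldodeca-2,6,10-trien-1-ol | O=S(=O)(c1ccccc1)C/C=C(/C)CC/C=C(\C)CC/C=C(\C)CO | intermediate
5 | [(2S,3S)-3-[(3E,7Z)-9-(benzenesulfonyl)-3,7-dimethylnona-3,7-dien-1-yl]-2-methyloxiran-2-yl]methanol | O=S(=O)(c1ccccc1)C/C=C(/C)CC/C=C(\C)CC[C@@H]1O[C@@]1(C)CO | intermediate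
6 | dilithiated epoxy sulfone (lithium alkoxide and alpha-sulfonyl allyl anion of 5; not isolated) | [Li+].[Li+].O=S(=O)(c1ccccc1)[CH-]/C=C(/C)CC/C=C(\C)CC[C@@H]1O[C@@]1(C)C[O-] | intermediate
7 | (2R)-2-[(1R,3Z,7E)-2-(benzenesulfonyl)-4,8-dimethylcyclodeca-3,7-dien-1-yl]propane-1,2-diol (both epimers at ring C2) | O=S(=O)(c1ccccc1)C2/C=C(/C)CC/C=C(\C)CC[C@@H]2[C@@](C)(O)CO | intermediate
8 | (2R)-2-[(1S,3Z,7E)-4,8-dimethylcyclodeca-3,7-dien-1-yl]propane-1,2-diol | C1/C=C(/C)CC/C=C(\C)CC[C@@H]1[C@@](C)(O)CO | intermediate
9 | 1-[(1S,3Z,7E)-4,8-dimethylcyclodeca-3,7-dien-1-yl]ethan-1-one ((7S,1(10)E,4Z)-13-norgermacra-1(10),4-dien-11-one) | C1/C=C(/C)CC/C=C(\C)CC[C@@H]1C(C)=O | intermediate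
10 | magnolol (5,5'-di(prop-2-en-1-yl)[1,1'-biphenyl]-2,2'-diol) | C=CCc1ccc(O)c(-c2cc(CC=C)ccc2O)c1 | starting material
11 | 1-[(2S,4aR,8R,8aS)-8-{[2'-hydroxy-5,5'-di(prop-2-en-1-yl)[1,1'-biphenyl]-2-yl]oxy}-4a,8-dimethyldecahydronaphthalen-2-yl]ethan-1-one (cis-fused; 4R,5S,7S,10R) | C=CCc1ccc(O)c(-c2cc(CC=C)ccc2O[C@]2(C)CCC[C@]3(C)CC[C@H](C(C)=O)C[C@@H]32)c1 | intermediate
12 | 1-[(2R,4aR,8R,8aS)-8-{[2'-hydroxy-5,5'-di(prop-2-en-1-yl)[1,1'-biphenyl]-2-yl]oxy}-4a,8-dimethyldecahydronaphthalen-2-yl]ethan-1-one (cis-fused; 4R,5S,7R,10R) | C=CCc1ccc(O)c(-c2cc(CC=C)ccc2O[C@]2(C)CCC[C@]3(C)CC[C@@H](C(C)=O)C[C@@H]32)c1 | intermediate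
13 | 2-[(2R,4aR,8R,8aS)-8-{[2'-hydroxy-5,5'-di(prop-2-en-1-yl)[1,1'-biphenyl]-2-yl]oxy}-4a,8-dimethyldecahydronaphthalen-2-yl]propan-2-ol | C=CCc1ccc(O)c(-c2cc(CC=C)ccc2O[C@]2(C)CCC[C@]3(C)CC[C@@H](C(C)(C)O)C[C@@H]32)c1 | target

**Step count and risks**

Total steps: 10. Longest linear sequence: 10 steps (1 to 13); magnolol 10 enters at step 8.

Steps most likely to fail:

1. Step 8. The cationic centre at C4 may lose a proton or alkylate the arene carbon instead of being captured at oxygen, the acid may re-ionize the new tertiary aryl ether, and the small acetyl group may give incomplete facial control. The fallback replaces the proton by a selenium electrophile, so no strong acid is present. It sets out from 9 and 10: N-(phenylseleno)phthalimide with catalytic camphorsulfonic acid in CH2Cl2 at −78 °C should give, by anti addition across C1=C10 with the same transannular closure and phenol capture, the C1-phenylselanyl ether F1. Radical deselenation (Bu3SnH, AIBN, toluene, 80 °C) returns to the route at 11.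

2. Step 9. The C7 equilibrium may lie too little on the side of the 7R epimer, because the gain from removing the methyl/methyl 1,3-diaxial interaction is partly offset by the axial aryloxy group. The fallback replaces thermodynamic control by reagent-controlled kinetic protonation. It sets out from 11: Me3SiCl, Et3N, DMF, 80 °C should give the more substituted C7=C11 silyl enol ether with the phenol silylated, the bis-silyl enol ether F2. Protonation with a chiral BINOL-derived N-triflyl phosphoramide catalyst (antipode chosen by trial) and methanol as proton source in toluene at −78 °C returns to the route at 12.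

3. Step 5. Intermolecular alkylation and proton transfer within the dianion may outrun closure of the ten-membered ring. The fallback closes the ring from a mono-anion on an O-protected substrate, so no alkoxide sits next to the epoxide. It sets out from 5: t-BuMe2SiCl and imidazole in DMF give the silyl ether F3. n-BuLi (1.1 equiv) and DABCO in THF at high dilution, −78 to −20 °C, should give the macrocyclic silyl ether sulfone F4. PdCl2(dppp) with LiBHEt3 gives the desulfonylated silyl ether F5, and Bu4NF in THF returns to the route at 8.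

**Further compounds**

F1 | step 8 | C1-phenylselanyl derivative of 11 (eudesmane C1, selenium beta and equatorial, anti to the C5–C10 bond) | C=CCc1ccc(O)c(-c2cc(CC=C)ccc2O[C@]2(C)CC[C@@H]([Se]c4ccccc4)[C@]3(C)CC[C@H](C(C)=O)C[C@@H]32)c1
F2 | step 9 | C7=C11 trimethylsilyl enol ether of 11 with the phenol as trimethylsilyl ether (E/Z mixture at C7=C11) | C=CCc1ccc(O[Si](C)(C)C)c(-c2cc(CC=C)ccc2O[C@]2(C)CCC[C@]3(C)CCC(=C(C)O[Si](C)(C)C)C[C@@H]32)c1
F3 | step 5 | tert-butyldimethylsilyl ether of 5 | O=S(=O)(c1ccccc1)C/C=C(/C)CC/C=C(\C)CC[C@@H]1O[C@@]1(C)CO[Si](C)(C)C(C)(C)C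
F4 | step 5 | primary tert-butyldimethylsilyl ether of 7 (both epimers at ring C2) | O=S(=O)(c1ccccc1)C2/C=C(/C)CC/C=C(\C)CC[C@@H]2[C@@](C)(O)CO[Si](C)(C)C(C)(C)C
F5 | step 5 | primary tert-butyldimethylsilyl ether of 8 | C1/C=C(/C)CC/C=C(\C)CC[C@@H]1[C@@](C)(O)CO[Si](C)(C)C(C)(C)C
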